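**Strategy.** The tridepside is cut at its two aryl ester bonds, and the plan rests on building the terminal acid ring C from a 2-pyrone. A 4-benzyloxy-6-methyl-2-pyrone-5-carboxylate already carries C1''(CO2Bn), C2''(OBn), C3''(H) and C6''(CH3). Cycloaddition with ketene bis(trimethylsilyl) acetal forms C5''–C6'' and C3''–C4'', and loss of CO2 and silanol gives the arene in one operation. The step exploits the meta-dioxygenated ring C, whose O2'' (phenol) and O4'' (ester oxygen) must differ: O2'' arrives benzylated from the pyrone, O4'' arrives free from the acetal. The free O4'' is then acylated by the benzyl-protected ring A–ring B acid, and one hydrogenolysis unmasks the target.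

Key step: step 4

Remark: ring A is the 3,4-dihydroxy-2-methoxy-6-methylbenzoyl unit (C1–C6), ring B the central orsellinate (C1'–C6') and ring C the terminal orsellinic acid (C1''–C6''). The target has no stereocentre, and all five starting materials are taken to be catalogue compounds.

**Route**

Step 1
Reactants: 1 dibenzyl 3-oxopentanedioate; 2 acetyl chloride
Product: 4 benzyl 4-hydroxy-6-methyl-2-oxo-2H-pyran-5-carboxylate, via dibenzyl 2-acetyl-3-oxopentanedioate 3 (not isolated)
Conditions: MgCl2, pyridine, CH2Cl2, 0 °C to rt; aq. HCl wash; then DBU, toluene, 90 °C; acidify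
Reagents that add atoms: none
Why: Magnesium chelation makes the β-keto ester enolate of 1 react with acetyl chloride at carbon (soft-enolisation, Claisen-type C-acylation), and on warming with the amidine base the acetyl enol oxygen lactonises onto the remote benzyl ester with loss of benzyl alcohol, the only six-membered closure open to 3, to give the 4-hydroxy-2-pyrone.

Step 2
Reactants: 4 benzyl 4-hydroxy-6-methyl-2-oxo-2H-pyran-5-carboxylate
Product: 5 benzyl 4-(benzyloxy)-6-methyl-2-oxo-2H-pyran-5-carboxylate
Conditions: BnOH, PPh3, DIAD, THF, 0 °C to rt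
Reagents that add atoms: benzyl alcohol, OCc1ccccc1
Why: The acidic vinylogous acid OH of a 4-hydroxy-2-pyrone is a good Mitsunobu pronucleophile and should be alkylated at O4, avoiding the C3-benzylation that benzyl halides and base can cause.

Step 3
Reactants: 6 trimethylsilyl acetate
Product: 7 1,1-bis(trimethylsilyloxy)ethene
Conditions: LiN(i-Pr)2, THF, −78 °C; Me3SiCl, −78 °C to rt; distil
Reagents that add atoms: chlorotrimethylsilane, C[Si](C)(C)Cl
Why: Deprotonation of the silyl ester and O-silylation of its lithium enolate (enolate trapping) should give the ketene bis(silyl) acetal, which is distilled and used at once.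

Step 4
Reactants: 5 benzyl 4-(benzyloxy)-6-methyl-2-oxo-2H-pyran-5-carboxylate; 7 1,1-bis(trimethylsilyloxy)ethene
Product: 11 benzyl 2-(benzyloxy)-4-hydroxy-6-methylbenzoate, via bicyclic lactone cycloadduct 8 (not isolated), via cyclohexadiene bis-silyl ketal 9 (not isolated), via aryl trimethylsilyl ether 10 (not isolated)
Conditions: 7 (4 equiv), toluene, 120 °C, sealed tube; then 1 M HCl, THF, rt
Reagents that add atoms: none
Why: The electron-poor pyrone diene (C3=C4–C5=C6, lowered in energy by the lactone carbonyl and the C5 ester) and the electron-rich ketene acetal should combine in an inverse-electron-demand Diels–Alder reaction, asynchronous with the acetal CH2 bonding first to pyrone C6 and the acetal carbon then closing onto C3 to give the 2-oxabicyclo[2.2.2]octenone 8. Cycloreversion of 8 expels CO2 to give diene 9, 1,2-elimination of trimethylsilanol across C4''–C5'' aromatises it to silyl ether 10, and the acidic work-up frees the phenol. The closest known reaction type is the pyrone-to-benzoate conversion of 2-pyrone-5-carboxylates (coumalates, isodehydroacetates) with 1,1-dialkoxyethenes. Ring C is closed intermolecularly as a six-membered carbocycle by [4+2] union of the four pyrone carbons C3–C6 with the two acetal carbons (bonds C5''–C6'' and C3''–C4''). The two bridgehead stereocentres of 8 are transient and vanish on aromatisation, so no stereocontrol is needed. The selectivity required is regiochemical, CH2 to C6 and not to C3: C6 is the conjugate-acceptor carbon of both the C5 ester and the lactone carbonyl whereas C3 is the electron-rich β-carbon of the C4 enol ether, and since both acetal oxygens are silylated, aromatisation can only leave a silyloxy group at C4'' while the pyrone 4-benzyloxy group becomes O2''.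

Step 5
Reactants: 12 2,3,4-trimethoxy-6-methylbenzaldehyde
Product: 13 2,3,4-trihydroxy-6-methylbenzaldehyde
Conditions: BBr3 (4 equiv), CH2Cl2, −78 °C to rt; then H2O
Reagents that add atoms: none
Why: Boron tribromide should cleave all three aryl methyl ethers by complexation and bromide attack on methyl (Lewis-acid ether dealkylation), the aldehyde being recovered on aqueous work-up.

Step 6
Reactants: 13 2,3,4-trihydroxy-6-methylbenzaldehyde
Product: 14 3,4-bis(benzyloxy)-2-hydroxy-6-methylbenzaldehyde
Conditions: BnBr (2.05 equiv), K2CO3 (2.2 equiv), DMF, rt, N2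
Reagents that add atoms: benzyl bromide, BrCc1ccccc1
Why: Williamson etherification with two equivalents of benzyl bromide should take the 4-OH (para to the formyl group, most acidic) and then the 3-OH, while the 2-OH is held back by its hydrogen bond to the formyl oxygen, the selectivity known for 2,3,4-trihydroxyphenyl ketones and aldehydes.

Step 7
Reactants: 14 3,4-bis(benzyloxy)-2-hydroxy-6-methylbenzaldehyde
Product: 15 3,4-bis(benzyloxy)-2-methoxy-6-methylbenzaldehyde
Conditions: MeI, K2CO3, DMF, 40 °C
Reagents that add atoms: iodomethane, CI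
Why: With the other phenols capped, the chelated 2-OH is the only nucleophile left and should be methylated under slightly more forcing Williamson conditions, fixing the O2 methyl ether of ring A.

Step 8
Reactants: 15 3,4-bis(benzyloxy)-2-methoxy-6-methylbenzaldehyde
Product: 16 3,4-bis(benzyloxy)-2-methoxy-6-methylbenzoic acid
Conditions: NaClO2, NaH2PO4, 2-methylbut-2-ene, t-BuOH–THF–H2O, rt
Reagents that add atoms: sodium chlorite, [Na+].[O-]Cl=O
Why: Pinnick oxidation should convert the hindered, electron-rich aldehyde into the acid under buffered conditions, the alkene removing hypochlorous acid so that the ring is not chlorinated and the benzyl ethers stay intact.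

Step 9
Reactants: 16 3,4-bis(benzyloxy)-2-methoxy-6-methylbenzoic acid; 17 2,4-dihydroxy-6-methylbenzaldehyde
Product: 18 4-formyl-3-hydroxy-5-methylphenyl 3,4-bis(benzyloxy)-2-methoxy-6-methylbenzoate
Conditions: DCC, DMAP (cat.), CH2Cl2, 0 °C to rt
Reagents that add atoms: none
Why: In this Steglich esterification the acylpyridinium ion from 16 should acylate the free 4-OH of 17, whereas the 2-OH is deactivated by chelation to the ortho formyl group, so a single depside ester (ring A carbonyl to O4') is expected.

Step 10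
Reactants: 18 4-formyl-3-hydroxy-5-methylphenyl 3,4-bis(benzyloxy)-2-methoxy-6-methylbenzoate
Product: 19 3-(benzyloxy)-4-formyl-5-methylphenyl 3,4-bis(benzyloxy)-2-methoxy-6-methylbenzoate
Conditions: BnBr, K2CO3, DMF, rt
Reagents that add atoms: benzyl bromide, BrCc1ccccc1
Why: Williamson benzylation of the remaining chelated phenol should proceed while the di-ortho-substituted (2-methoxy-6-methyl) benzoate ester is too hindered to be cleaved or transferred by carbonate or phenoxide under these mild conditions.

Step 11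
Reactants: 19 3-(benzyloxy)-4-formyl-5-methylphenyl 3,4-bis(benzyloxy)-2-methoxy-6-methylbenzoate
Product: 20 2-(benzyloxy)-4-{[3,4-bis(benzyloxy)-2-methoxy-6-methylbenzoyl]oxy}-6-methylbenzoic acid
Conditions: NaClO2, NaH2PO4, 2-methylbut-2-ene, t-BuOH–THF–H2O, rt
Reagents that add atoms: sodium chlorite, [Na+].[O-]Cl=O
Why: Pinnick oxidation is mild and weakly acidic, so the aldehyde should be converted into the ring B carboxylic acid without touching the depside ester or the benzyl ethers.

Step 12
Reactants: 20 2-(benzyloxy)-4-{[3,4-bis(benzyloxy)-2-methoxy-6-methylbenzoyl]oxy}-6-methylbenzoic acid; 11 benzyl 2-(benzyloxy)-4-hydroxy-6-methylbenzoate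
Product: 21 benzyl 2-(benzyloxy)-4-[(2-(benzyloxy)-4-{[3,4-bis(benzyloxy)-2-methoxy-6-methylbenzoyl]oxy}-6-methylbenzoyl)oxy]-6-methylbenzoate
Conditions: DCC, DMAP (cat.), CH2Cl2, 0 °C to rt
Reagents that add atoms: none
Why: In this Steglich esterification 11 offers a single unhindered phenol (O4'', flanked by two ring hydrogens) and acid 20 carries no free hydroxyl, so only the second depside bond can form.

Step 13
Reactants: 21 benzyl 2-(benzyloxy)-4-[(2-(benzyloxy)-4-{[3,4-bis(benzyloxy)-2-methoxy-6-methylbenzoyl]oxy}-6-methylbenzoyl)oxy]-6-methylbenzoate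
Product: 22 4-{[4-({3,4-dihydroxy-2-methoxy-6-methylbenzoyl}oxy)-2-hydroxy-6-methylbenzoyl]oxy}-2-hydroxy-6-methylbenzoic acid (CNP0277338.0)
Conditions: H2 (1 atm), 10% Pd/C, EtOAc–THF, rt
Reagents that add atoms: none
Why: Catalytic hydrogenolysis should cleave the four benzyl ethers and the benzyl ester in one operation, while the two aryl ester (depside) bonds and the methyl ether are inert to these conditions and no stereocentre is involved.

**Compound list**

1 | dibenzyl 3-oxopentanedioate | O=C(CC(=O)OCc1ccccc1)CC(=O)OCc1ccccc1 | starting material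
2 | acetyl chloride | CC(=O)Cl | starting material
3 | dibenzyl 2-acetyl-3-oxopentanedioate (racemic, enolised, configurationally labile) | CC(=O)C(C(=O)OCc1ccccc1)C(=O)CC(=O)OCc1ccccc1 | intermediate
4 | benzyl 4-hydroxy-6-methyl-2-oxo-2H-pyran-5-carboxylate | CC1=C(C(=O)OCc2ccccc2)C(O)=CC(=O)O1 | intermediate
5 | benzyl 4-(benzyloxy)-6-methyl-2-oxo-2H-pyran-5-carboxylate | CC1=C(C(=O)OCc2ccccc2)C(OCc2ccccc2)=CC(=O)O1 | intermediate
6 | trimethylsilyl acetate | CC(=O)O[Si](C)(C)C | starting material
7 | 1,1-bis(trimethylsilyloxy)ethene | C=C(O[Si](C)(C)C)O[Si](C)(C)C | intermediate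
8 | benzyl 5-(benzyloxy)-1-methyl-3-oxo-8,8-bis(trimethylsilyloxy)-2-oxabicyclo[2.2.2]oct-5-ene-6-carboxylate (racemic, one enantiomer drawn; bridgehead configuration fixed by the bicycle) | C[C@]12OC(=O)[C@H](C(OCc3ccccc3)=C1C(=O)OCc4ccccc4)C(O[Si](C)(C)C)(O[Si](C)(C)C)C2 | intermediate
9 | benzyl 6-(benzyloxy)-2-methyl-4,4-bis(trimethylsilyloxy)cyclohexa-1,5-diene-1-carboxylate | CC1=C(C(=O)OCc2ccccc2)C(OCc2ccccc2)=CC(O[Si](C)(C)C)(O[Si](C)(C)C)C1 | intermediate
10 | benzyl 2-(benzyloxy)-6-methyl-4-(trimethylsilyloxy)benzoate | Cc1cc(O[Si](C)(C)C)cc(OCc2ccccc2)c1C(=O)OCc1ccccc1 | intermediate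
11 | benzyl 2-(benzyloxy)-4-hydroxy-6-methylbenzoate | Cc1cc(O)cc(OCc2ccccc2)c1C(=O)OCc1ccccc1 | intermediate
12 | 2,3,4-trimethoxy-6-methylbenzaldehyde | COc1cc(C)c(C=O)c(OC)c1OC | starting material
13 | 2,3,4-trihydroxy-6-methylbenzaldehyde | Cc1cc(O)c(O)c(O)c1C=O | intermediate
14 | 3,4-bis(benzyloxy)-2-hydroxy-6-methylbenzaldehyde | Cc1cc(OCc2ccccc2)c(OCc2ccccc2)c(O)c1C=O | intermediate
15 | 3,4-bis(benzyloxy)-2-methoxy-6-methylbenzaldehyde | COc1c(OCc2ccccc2)c(OCc2ccccc2)cc(C)c1C=O | intermediate
16 | 3,4-bis(benzyloxy)-2-methoxy-6-methylbenzoic acid | COc1c(OCc2ccccc2)c(OCc2ccccc2)cc(C)c1C(=O)O | intermediate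
17 | 2,4-dihydroxy-6-methylbenzaldehyde | Cc1cc(O)cc(O)c1C=O | starting material
18 | 4-formyl-3-hydroxy-5-methylphenyl 3,4-bis(benzyloxy)-2-methoxy-6-methylbenzoate | COc1c(OCc2ccccc2)c(OCc2ccccc2)cc(C)c1C(=O)Oc1cc(C)c(C=O)c(O)c1 | intermediate
19 | 3-(benzyloxy)-4-formyl-5-methylphenyl 3,4-bis(benzyloxy)-2-methoxy-6-methylbenzoate | COc1c(OCc2ccccc2)c(OCc2ccccc2)cc(C)c1C(=O)Oc1cc(C)c(C=O)c(OCc2ccccc2)c1 | intermediate
20 | 2-(benzyloxy)-4-{[3,4-bis(benzyloxy)-2-methoxy-6-methylbenzoyl]oxy}-6-methylbenzoic acid | COc1c(OCc2ccccc2)c(OCc2ccccc2)cc(C)c1C(=O)Oc1cc(C)c(C(=O)O)c(OCc2ccccc2)c1 | intermediate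
21 | benzyl 2-(benzyloxy)-4-[(2-(benzyloxy)-4-{[3,4-bis(benzyloxy)-2-methoxy-6-methylbenzoyl]oxy}-6-methylbenzoyl)oxy]-6-methylbenzoate | COc1c(OCc2ccccc2)c(OCc2ccccc2)cc(C)c1C(=O)Oc1cc(C)c(C(=O)Oc2cc(C)c(C(=O)OCc3ccccc3)c(OCc3ccccc3)c2)c(OCc2ccccc2)c1 | intermediate
22 | 4-{[4-({3,4-dihydroxy-2-methoxy-6-methylbenzoyl}oxy)-2-hydroxy-6-methylbenzoyl]oxy}-2-hydroxy-6-methylbenzoic acid | COc1c(O)c(O)cc(C)c1C(=O)Oc1cc(C)c(C(=O)Oc2cc(C)c(C(=O)O)c(O)c2)c(O)c1 | target

**Step count and risks**

Total step count: 13. Longest linear sequence: 9 steps (steps 5 to 13, from 12 to 22). The ring C branch is 5 steps (1, 2, 4, 12, 13).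

Steps most likely to fail:

Step 4. The cycloaddition may be too slow, because the 4-benzyloxy and 6-methyl donors raise the pyrone LUMO, while the silyl ketene acetal is consumed by thermal silyl migration or adventitious desilylation. Conjugate addition at C6 without ring closure is a second way for it to go wrong. The fallback abandons the cycloaddition for classical arene functionalisation; it sets out from 17 and returns at 11. Selective 4-O-protection of 17 (MOMCl, i-Pr2NEt, CH2Cl2, 0 °C; the 2-OH is chelated) should give 2-hydroxy-4-(methoxymethoxy)-6-methylbenzaldehyde F1. Benzylation (BnBr, K2CO3, DMF) should give 2-(benzyloxy)-4-(methoxymethoxy)-6-methylbenzaldehyde F2. Pinnick oxidation should give 2-(benzyloxy)-4-(methoxymethoxy)-6-methylbenzoic acid F3. Carboxylate alkylation (BnBr, KHCO3, DMF) should give benzyl 2-(benzyloxy)-4-(methoxymethoxy)-6-methylbenzoate F4. Acetal cleavage (HCl, MeOH–THF, 40 °C) then delivers 11.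

Step 6. Over-alkylation to the tribenzyl ether, incomplete alkylation, or air oxidation of the pyrogallol anion may erode the selectivity between the three phenols. The fallback replaces selective protection by exhaustive protection and chelation-directed deprotection; it sets out from 13 and returns at 14. Benzylation with excess BnBr (K2CO3, DMF, 60 °C) should give 2,3,4-tris(benzyloxy)-6-methylbenzaldehyde F5. MgBr2·OEt2 in toluene–Et2O at reflux should then cleave only the benzyl ether ortho to the formyl group, through the magnesium chelate, to give 14.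

Step 10. The new depside bond is an aryl ester whose leaving phenoxide is para to a formyl group, so base-mediated cleavage or intermolecular acyl transfer may compete with benzylation. The fallback leaves the 2'-OH unprotected; it sets out from 18 and returns at 22. Pinnick oxidation of 18 should give 4-{[3,4-bis(benzyloxy)-2-methoxy-6-methylbenzoyl]oxy}-2-hydroxy-6-methylbenzoic acid F6. Carbodiimide coupling with 11 (DCC, toluene, rt; the hydrogen-bonded ortho hydroxyl of a salicylic acid is tolerated in depside couplings) should give benzyl 2-(benzyloxy)-4-[(4-{[3,4-bis(benzyloxy)-2-methoxy-6-methylbenzoyl]oxy}-2-hydroxy-6-methylbenzoyl)oxy]-6-methylbenzoate F7. Hydrogenolysis (H2, 10% Pd/C, EtOAc–THF) then gives 22.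

**Further compounds**

F1 | step 4 | 2-hydroxy-4-(methoxymethoxy)-6-methylbenzaldehyde | COCOc1cc(C)c(C=O)c(O)c1
F2 | step 4 | 2-(benzyloxy)-4-(methoxymethoxy)-6-methylbenzaldehyde | COCOc1cc(C)c(C=O)c(OCc2ccccc2)c1
F3 | step 4 | 2-(benzyloxy)-4-(methoxymethoxy)-6-methylbenzoic acid | COCOc1cc(C)c(C(=O)O)c(OCc2ccccc2)c1
F4 | step 4 | benzyl 2-(benzyloxy)-4-(methoxymethoxy)-6-methylbenzoate | COCOc1cc(C)c(C(=O)OCc2ccccc2)c(OCc2ccccc2)c1
F5 | step 6 | 2,3,4-tris(benzyloxy)-6-methylbenzaldehyde | Cc1cc(OCc2ccccc2)c(OCc2ccccc2)c(OCc2ccccc2)c1C=O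
F6 | step 10 | 4-{[3,4-bis(benzyloxy)-2-methoxy-6-methylbenzoyl]oxy}-2-hydroxy-6-methylbenzoic acid | COc1c(OCc2ccccc2)c(OCc2ccccc2)cc(C)c1C(=O)Oc1cc(C)c(C(=O)O)c(O)c1
F7 | step 10 | benzyl 2-(benzyloxy)-4-[(4-{[3,4-bis(benzyloxy)-2-methoxy-6-methylbenzoyl]oxy}-2-hydroxy-6-methylbenzoyl)oxy]-6-methylbenzoate | COc1c(OCc2ccccc2)c(OCc2ccccc2)cc(C)c1C(=O)Oc1cc(C)c(C(=O)Oc2cc(C)c(C(=O)OCc3ccccc3)c(OCc3ccccc3)c2)c(O)c1
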